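Does Thursday's flask, with more catalyst and more time than Saturday's, also end with more target, and by how much?

| setting | north-west | south-west | Thursday's | Saturday's |
|---|---|---|---|---|
| substrate | 0.25 M | 0.25 M | 0.25 M | 0.25 M |
| gas | 150 mM (held) | 150 mM (held) | 150 mM (held) | 150 mM (held) |
| free catalyst | 21 mM | 66 mM | 50 mM | 15 mM |
| temperature | 95 °C | 106 °C | 100 °C | 100 °C |
| remark | run made earlier | run made earlier |  |  |
| time |  |  | 4.0 min | 1.0 min |

| run | time / min | target / % | substrate / % |
|---|---|---|---|
| north-west | 0.250 | 0.8 | 99.9 |
| north-west | 0.417 | 0.8 | 98.4 |
| north-west | 0.833 | 2.0 | 94.4 |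
| north-west | 1.33 | 4.2 | 89.2 |
| north-west | 3.00 | 14.9 | 80.0 |
| south-west | 0.250 | 0.8 | 96.3 |
| south-west | 0.667 | 7.5 | 86.7 |
| south-west | 1.33 | 20.2 | 68.1 |
| south-west | 2.00 | 37.7 | 50.7 |
| south-west | 3.00 | 61.1 | 29.8 |

(standard deviation of a reading: 1 percentage point)

1. the winner by amount of target, in percent of the substrate charged; "neither" if no more than 2 percentage points parts them (Thursday's / Saturday's / neither)
2. how much target is there at the end, in percent of the substrate charged: Thursday's
3. how much target is there at the end, in percent of the substrate charged: Saturday's

- at the start none of the gas is in solution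

My own view is a pump with a delay. In each run I replace the late curve by the straight line through the last two readings. I divide its slope by the catalyst charge, taken as a share of the substrate charge. That gives 0.763 /min in the north-west run and 0.886 /min in the south-west run. Since 100 °C lies between their temperatures, I take the mean, the working turnover (a turnover frequency per catalyst charged), 0.825 /min.

Each line meets zero target late, at 0.674 min and 0.389 min. Their mean, 0.532 min, is my induction period.

For a flask at 100 °C with the substrate and gas charges of the runs, I reckon target as working turnover times catalyst share times time past the delay. Thursday's flask gets 57.2% and Saturday's 2.32%. Using either run's turnover in place of the mean moves Thursday's figure by 4.3 percentage points.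

The forecast takes the other view, a bound form that must build up: “it looks like a catalyst-bound complex”. It says Thursday's, with 50% against 3%. We agree on the winner and part on Thursday's flask by 7.2 points.

The simulation gives Thursday's: 57.4% against 3.30%.

    reagent + free catalyst ⇌ catalyst intermediate A (K = 132 /M, k = 281 /M/min, Ea = 73.0 kJ/mol, ΔH = −21.0 kJ/mol)
    substrate + catalyst intermediate A → catalyst intermediate B (k = 17.7 /M/min, Ea = 70.0 kJ/mol)
    catalyst intermediate B ⇌ free catalyst + target (K = 0.220 M, k = 1.73 /min, Ea = 101 kJ/mol, ΔH = 12.0 kJ/mol)
    gas ⇌ reagent, rate k4*(csat - [reagent]) (kL = 0.573 /min)
    (constants at 100 °C)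

Thursday's flask lands nearer my line, off by 0.20 points against the forecast's 7.4 points. Saturday's short flask is the forecast's ground: it is off by 0.3 points, my line by 0.98 points. Neither flask has come to rest at its asked time, with 33% of the substrate left in Thursday's flask and 93% in Saturday's. My line reaches the whole charge in Thursday's flask at 6.60 min, and by 40.0 min that flask holds 99.0% target and 0% substrate. Saturday's flask at 10.0 min holds 56.7% target against the line's 46.8%, with 40.3% of its substrate still there.

The earlier runs and the new flask were generated by integration with made-up constants; noise was put on by code.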